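The runs were generated by integration for substances that don't exist, and the scatter is random.

Two chemists stand at the board over this flask. They agree that the steps forming left-handed product run one way, so the best time is the limit of 5.0 h. They part on how much stands there by then.

all flasks: left-handed substrate 0.37 M; right-handed substrate 0.37 M; solid reagent 1.48 M; free catalyst 9.3 mM; added ligand 26 mM
- south: racemization catalyst 5 mM; run made earlier
- south-east: racemization catalyst 11 mM; run made earlier
- flask: racemization catalyst 7.4 mM; time 5.0 h

| south: time / h | south: left-handed product / % | south-east: time / h | south-east: left-handed product / % |
|---|---|---|---|
| 1.33 | 6.0 | 1.33 | 5.1 |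
| 1.50 | 7.3 | 1.50 | 4.5 |
| 2.00 | 9.7 | 2.00 | 9.8 |
| 2.50 | 13.4 | 2.50 | 14.4 |
| 3.00 | 16.5 | 3.00 | 17.4 |

(readings scatter by 1 percentage point)

* the best time, 5.0 h at the latest, for left-handed product
* the amount of left-handed product, in percent of the left-handed substrate and right-handed substrate together charged, at that time
* the first time at which left-handed product reaches 15%, in the same percent

- free catalyst is single-handed; left-handed substrate and right-handed substrate are mirror images of each other, charged as a racemate, each of them at the stated concentration
- as a solid, counted per litre of solution: solid reagent
- steps under discussion: left-handed substrate + racemization catalyst <-> right-handed substrate + racemization catalyst; solid reagent <-> partner; partner + free catalyst + left-handed substrate -> free catalyst + left-handed product; partner + free catalyst + right-handed substrate -> free catalyst + right-handed product; free catalyst + added ligand <-> idle complex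
- at the start none of the solid reagent is in solution

Both start from the same reading. The south and south-east runs end 0.9 percentage points apart at 3.00 h, with a scatter of 1 point on a reading. So this flask, whose 7.4 mM of racemization catalyst lies between their 5 mM and 11 mM, is read from their mean. The rise of that mean from first to last reading, per hour and as a fraction of both substrates charged, is 0.0683 h⁻¹, and this hourly gain carries the argument. Drawn back, the line meets zero at 0.517 h.

The first chemist keeps the gain constant and extends the line from the last mean reading: 30.6% at the limit, and the 15% level at 2.71 h.

The second treats both substrates as one store, joined by the racemization catalyst and drained pseudo-first-order, so the gain falls with what is left. Starting at the same zero, this gives 26.4% at the limit and the level at 2.90 h.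

The forecast sets 28% at 5 h, between the drain and the line, and the level at 2.72 h, close to the line's 2.71 h; of its own figure of about 25% without racemization it says “Racemization partly replenishes it”.

The flask gives 29.7% at 5.00 h and reaches the level at 2.69 h.

    left-handed substrate + racemization catalyst ⇌ right-handed substrate + racemization catalyst, rate k1*[racemization catalyst]*[left-handed substrate] forward; the back reaction follows from the equilibrium constant (k = 0.0460 M⁻¹ s⁻¹)
    solid reagent ⇌ partner, rate k2*(cs2 - [partner]) while solid is left; crystals form when [partner] > cs2 (solubility = 0.220 M, k = 1.70 × 10⁻⁴ s⁻¹)
    partner + free catalyst + left-handed substrate → free catalyst + left-handed product (k = 1.50 M⁻² s⁻¹)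
    partner + free catalyst + right-handed substrate → free catalyst + right-handed product (k = 0.490 M⁻² s⁻¹)
    free catalyst + added ligand ⇌ idle complex (K = 1600 M⁻¹, k = 0.550 M⁻¹ s⁻¹)

That 29.7% lies nearer the line than the drain, and from 2.50 h to 5.00 h the flask gained 0.0639 h⁻¹ against the hourly gain of 0.0683 h⁻¹. Over those hours left-handed substrate fell from 39.9% to 29.3% while partner rose from 0.0956 M to 0.113 M, being made 1.11 times faster than used up at the limit. Left until 12 h, this flask has 9.42% of left-handed substrate and 0.164 M of partner, and its 59.8% of left-handed product lies nearer the drain's 54.3% than the line's 78.4%.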